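**Plan**
1. Target: the (2R)-flavanone with prenyl groups at C6, C3′ and C5′ (prenyl = 3-methylbut-2-en-1-yl, MOM = methoxymethyl). Retrosynthesis: remove three MOM ethers, then cut C2–C3 of the pyranone ring. This leads to a racemic cyclic aryl/enol acetal, a 2-aryl-4-methylidene-4H-1,3-benzodioxine.
2. That acetal is cut at its exocyclic C=CH2 (lactone methylenation) and at the two acetal C–O bonds, giving an A-ring salicylic acid and the B-ring aldehyde. The aryl–prenyl bonds are cut last (para-Claisen–Cope on ring A, Suzuki coupling on ring B).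
3. Forward: ring A is protected, O-prenylated, rearranged and saponified; ring B is protected and doubly prenylated. Acetalisation joins them in a temporary 1,3-dioxinone ring, which is methylenated. An acid-catalysed O→C (Petasis–Ferrier-type) rearrangement then opens the dioxine ring and closes the pyranone ring. MOM removal ends the route.
4. Enabling feature: C2 is bound to O1 and is benzylic to the 4′-oxygenated B ring, so it ionises to a doubly stabilised aryloxycarbenium ion. The C4 enol sits ortho to O1 on ring A, so C3 can reach C2. The temporary O3 (the former carboxyl oxygen) acts as leaving group and enol oxygen and is used up in the key step.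
5. Stereochemistry: C2 is the only stereocentre. It is set in the key step by a chiral Brønsted acid after the racemic acetal centre has been erased in the planar cation (stereoconvergent). The 6-prenyl regiochemistry is fixed earlier by the Claisen–Cope step, which leaves free only the phenol that becomes O1.

Key step: step 9

Assumption: the sense of induction of the chiral acid in step 9 cannot be predicted with confidence, so the catalyst antipode that gives the (2R) product is to be fixed in a first small-scale run and then used.

**Step 1**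
Reactants: 1 methyl 2,4,6-trihydroxybenzoate
Product: 2 methyl 2-hydroxy-4,6-bis(methoxymethoxy)benzoate
Conditions: MOMCl (2.2 equiv), i-Pr2NEt, CH2Cl2, 0 °C to rt
Reagents that add atoms: chloromethyl methyl ether, COCCl
Why: O-alkylation (MOM protection) should take the 4-OH and one of the two equivalent ortho-OH groups, while the remaining ortho-OH is held in a hydrogen bond to the ester carbonyl and stays free.

**Step 2**
Reactants: 2 methyl 2-hydroxy-4,6-bis(methoxymethoxy)benzoate
Product: 3 methyl 2,4-bis(methoxymethoxy)-6-(prenyloxy)benzoate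
Conditions: prenyl bromide, K2CO3, acetone, reflux
Reagents that add atoms: prenyl bromide (1-bromo-3-methylbut-2-ene), CC(C)=CCBr
Why: Williamson ether synthesis, in which the carbonate should deprotonate the hydrogen-bonded phenol and the phenoxide should displace the allylic bromide by SN2, as is routine for 2-hydroxyaryl carbonyl compounds.

**Step 3**
Reactants: 3 methyl 2,4-bis(methoxymethoxy)-6-(prenyloxy)benzoate
Product: 6 methyl 6-hydroxy-2,4-bis(methoxymethoxy)-3-prenylbenzoate, via ortho-dienone 4 (not isolated), via para-dienone 5 (not isolated)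
Conditions: N,N-diethylaniline, 200 °C, argon
Reagents that add atoms: none
Why: Tandem aromatic Claisen/Cope rearrangement (para-Claisen), in which the first [3,3] shift puts a 1,1-dimethylallyl group on the only free ortho carbon, the crowded ortho-dienone should undergo a second [3,3] shift to the para carbon between the two MOM ethers faster than it enolises, and tautomerisation gives the linear prenyl group with the free OH next to the unsubstituted ring CH.

**Step 4**
Reactants: 6 methyl 6-hydroxy-2,4-bis(methoxymethoxy)-3-prenylbenzoate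
Product: 7 6-hydroxy-2,4-bis(methoxymethoxy)-3-prenylbenzoic acid
Conditions: KOH, EtOH/H2O, 80 °C; then 1 M HCl to pH 4 at 0 °C
Reagents that add atoms: potassium hydroxide, [K+].[OH-]
Why: Ester saponification (acyl–oxygen cleavage by hydroxide) should leave MOM ethers and the prenyl group untouched, and cold, mild acidification should avoid decarboxylation of the electron-rich salicylic acid.

**Step 5**
Reactants: 8 3,5-dibromo-4-hydroxybenzaldehyde
Product: 9 3,5-dibromo-4-(methoxymethoxy)benzaldehyde
Conditions: MOMCl, i-Pr2NEt, CH2Cl2, 0 °C to rt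
Reagents that add atoms: chloromethyl methyl ether, COCCl
Why: MOM protection of the acidic, dibromo-flanked phenol by O-alkylation should proceed cleanly and masks the phenol for the coupling and the later titanium step.

**Step 6**
Reactants: 9 3,5-dibromo-4-(methoxymethoxy)benzaldehyde
Product: 10 4-(methoxymethoxy)-3,5-diprenylbenzaldehyde
Conditions: prenylboronic acid pinacol ester (2.6 equiv), Pd-PEPPSI-IPent (4 mol %), aq KOH, THF, 65 °C
Reagents that add atoms: prenylboronic acid pinacol ester, CC(C)=CCB1OC(C)(C)C(C)(C)O1
Why: Double Suzuki–Miyaura coupling of the allylic boronate, in which the bulky NHC–palladium catalyst should enforce reductive elimination at the unsubstituted allyl terminus to give linear prenyl groups, while the MOM ether and the non-enolisable aldehyde are expected to survive.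

**Step 7**
Reactants: 7 6-hydroxy-2,4-bis(methoxymethoxy)-3-prenylbenzoic acid; 10 4-(methoxymethoxy)-3,5-diprenylbenzaldehyde
Product: 12 racemic 2-[4-(methoxymethoxy)-3,5-diprenylphenyl]-5,7-bis(methoxymethoxy)-6-prenyl-4H-1,3-benzodioxin-4-one, via bis-TMS derivative 11 (not isolated)
Conditions: HMDS, CH2Cl2, rt, evaporate; then 10, TMSOTf (15 mol %), CH2Cl2, −78 to −40 °C; pyridine quench
Reagents that add atoms: none
Why: Silyl-transfer acetalisation, in which the TMSOTf-activated aldehyde should be captured by the silyl ether and silyl ester oxygens to close the six-membered acylal ring with loss of hexamethyldisiloxane; only one phenol is free, so the ring oxygen falls next to C8–H, and the racemic acetal centre is of no consequence.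

**Step 8**
Reactants: 12 racemic 2-aryl-5,7-bis(methoxymethoxy)-6-prenyl-4H-1,3-benzodioxin-4-one
Product: 13 racemic 2-[4-(methoxymethoxy)-3,5-diprenylphenyl]-5,7-bis(methoxymethoxy)-4-methylidene-6-prenyl-4H-1,3-benzodioxine
Conditions: Cp2TiMe2 (2.5 equiv), toluene, 70 °C, dark; filtration through basic alumina (1% Et3N)
Reagents that add atoms: dimethyltitanocene, C[Ti](C)(C1C=CC=C1)C1C=CC=C1
Why: Petasis methylenation, in which thermally formed Cp2Ti=CH2 should convert the lactone carbonyl into the exocyclic enol ether by [2+2]/retro-[2+2] under neutral conditions that spare the acetal, the MOM ethers and the prenyl alkenes.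

**Step 9**
Reactants: 13 racemic 2-aryl-5,7-bis(methoxymethoxy)-4-methylidene-6-prenyl-4H-1,3-benzodioxine
Product: 15 (2R)-2-[4-(methoxymethoxy)-3,5-diprenylphenyl]-5,7-bis(methoxymethoxy)-6-prenylchroman-4-one, via aryloxycarbenium enol ion pair 14 (not isolated)
Conditions: confined BINOL-derived chiral imidodiphosphoric acid (5 mol %, antipode as per the assumption), 5 Å MS, toluene, −30 °C; Et3N quench
Reagents that add atoms: none
Why: Proposed new method: the chiral acid ionises the O3–C2 bond of the cyclic aryl/enol acetal to give ion pair 14, in which C2 is a planar aryloxycarbenium ion stabilised by O1 and by the para-oxygenated B ring and the C4 enol is held ortho to it on ring A; C3 of the enol then attacks C2 to form the C2–C3 bond, and loss of the enol proton gives the ketone and returns the catalyst. The closest known reaction types are the Petasis–Ferrier rearrangement of 4-methylene-1,3-dioxanes to tetrahydropyran-4-ones with aluminium Lewis acids, the chiral phosphoric acid catalysed aza-Petasis–Ferrier rearrangement of racemic hemiaminal vinyl ethers, and confined-acid catalysis of additions to oxocarbenium ions. The pyranone ring closes in the 6-(enolendo)-endo-trig mode. The acetal stereocentre of racemic 13 is erased in 14, so both enantiomers converge on one product, and the new C2 stereocentre is set under catalyst control by the confined chiral counter-anion, which should shield one face of the carbenium carbon while hydrogen-bonding the enol OH. The step needs C- over O-recombination and ionisation at C2 in preference to the MOM acetals: O-attack only regenerates 13 and stays reversible whereas C-attack ends in the stable ketone, and the doubly donor-stabilised benzylic C2 is by far the most ionisable acetal carbon of the molecule at low temperature.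

**Step 10**
Reactants: 15 (2R)-2-[4-(methoxymethoxy)-3,5-diprenylphenyl]-5,7-bis(methoxymethoxy)-6-prenylchroman-4-one
Product: 16 (2R)-5,7-dihydroxy-2-(4-hydroxy-3,5-diprenylphenyl)-6-prenylchroman-4-one
Conditions: 3 M HCl (aq), MeOH, 45 °C, stopped at full conversion
Reagents that add atoms: none
Why: Acid-catalysed solvolysis of the three MOM acetals in methanol should free the phenols, and the acidic medium avoids the phenoxide-driven retro-oxa-Michael opening that would scramble C2, provided the temperature is kept low enough to prevent addition of the phenols to the prenyl double bonds.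

**Compound list**
1 | methyl 2,4,6-trihydroxybenzoate | COC(=O)c1c(O)cc(O)cc1O | starting material
2 | methyl 2-hydroxy-4,6-bis(methoxymethoxy)benzoate | COC(=O)c1c(O)cc(OCOC)cc1OCOC | intermediate
3 | methyl 2,4-bis(methoxymethoxy)-6-[(3-methylbut-2-en-1-yl)oxy]benzoate | COC(=O)c1c(OCC=C(C)C)cc(OCOC)cc1OCOC | intermediate
4 | ortho-dienone: methyl 2,4-bis(methoxymethoxy)-5-(2-methylbut-3-en-2-yl)-6-oxocyclohexa-1,3-diene-1-carboxylate (racemic, not isolated) | COC(=O)C1=C(OCOC)C=C(OCOC)C(C(C)(C)C=C)C1=O | intermediate
5 | para-dienone: methyl 2,4-bis(methoxymethoxy)-3-(3-methylbut-2-en-1-yl)-6-oxocyclohexa-1,4-diene-1-carboxylate (racemic, not isolated) | COC(=O)C1=C(OCOC)C(CC=C(C)C)C(OCOC)=CC1=O | intermediate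
6 | methyl 6-hydroxy-2,4-bis(methoxymethoxy)-3-(3-methylbut-2-en-1-yl)benzoate | COC(=O)c1c(O)cc(OCOC)c(CC=C(C)C)c1OCOC | intermediate
7 | 6-hydroxy-2,4-bis(methoxymethoxy)-3-(3-methylbut-2-en-1-yl)benzoic acid | OC(=O)c1c(O)cc(OCOC)c(CC=C(C)C)c1OCOC | intermediate
8 | 3,5-dibromo-4-hydroxybenzaldehyde | O=Cc1cc(Br)c(O)c(Br)c1 | starting material
9 | 3,5-dibromo-4-(methoxymethoxy)benzaldehyde | O=Cc1cc(Br)c(OCOC)c(Br)c1 | intermediate
10 | 4-(methoxymethoxy)-3,5-bis(3-methylbut-2-en-1-yl)benzaldehyde | O=Cc1cc(CC=C(C)C)c(OCOC)c(CC=C(C)C)c1 | intermediate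
11 | trimethylsilyl 2,4-bis(methoxymethoxy)-3-(3-methylbut-2-en-1-yl)-6-(trimethylsilyloxy)benzoate (not isolated) | C[Si](C)(C)OC(=O)c1c(O[Si](C)(C)C)cc(OCOC)c(CC=C(C)C)c1OCOC | intermediate
12 | racemic 2-[4-(methoxymethoxy)-3,5-bis(3-methylbut-2-en-1-yl)phenyl]-5,7-bis(methoxymethoxy)-6-(3-methylbut-2-en-1-yl)-4H-1,3-benzodioxin-4-one | O=C1OC(c2cc(CC=C(C)C)c(OCOC)c(CC=C(C)C)c2)Oc2cc(OCOC)c(CC=C(C)C)c(OCOC)c21 | intermediate
13 | racemic 2-[4-(methoxymethoxy)-3,5-bis(3-methylbut-2-en-1-yl)phenyl]-5,7-bis(methoxymethoxy)-4-methylidene-6-(3-methylbut-2-en-1-yl)-4H-1,3-benzodioxine | C=C1OC(c2cc(CC=C(C)C)c(OCOC)c(CC=C(C)C)c2)Oc2cc(OCOC)c(CC=C(C)C)c(OCOC)c21 | intermediate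
14 | ring-opened ion pair: O-aryl oxocarbenium ion of the B-ring aldehyde on O1 with the free C4 enol ortho to it; the counter-ion is the chiral catalyst anion, not drawn (not isolated) | C=C(O)c1c(OCOC)c(CC=C(C)C)c(OCOC)cc1[O+]=Cc1cc(CC=C(C)C)c(OCOC)c(CC=C(C)C)c1 | intermediate
15 | (2R)-2-[4-(methoxymethoxy)-3,5-bis(3-methylbut-2-en-1-yl)phenyl]-5,7-bis(methoxymethoxy)-6-(3-methylbut-2-en-1-yl)-2,3-dihydro-4H-chromen-4-one | CC(C)=CCc1cc([C@H]2CC(=O)c3c(cc(OCOC)c(CC=C(C)C)c3OCOC)O2)cc(CC=C(C)C)c1OCOC | intermediate
16 | (2R)-5,7-dihydroxy-2-[4-hydroxy-3,5-bis(3-methylbut-2-en-1-yl)phenyl]-6-(3-methylbut-2-en-1-yl)-2,3-dihydro-4H-chromen-4-one | CC(C)=CCc1cc([C@H]2CC(=O)c3c(cc(O)c(CC=C(C)C)c3O)O2)cc(CC=C(C)C)c1O | target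

**Step count**
Total: 10 steps. Longest linear sequence: 8 steps (steps 1–4 and 7–10).

**Steps most likely to fail**

Step 9 (Proposed new method). The ion pair may close with poor facial discrimination, or it may be diverted from C–C closure into reversible C-protonation of the enol ether and hydrolysis by trace water. The fallback is the classical chalcone route, which uses only known chemistry; it sets out from 7 and 10 and comes back at 15. Acid 7 is treated with MeLi (3.5 equiv, THF, 0 °C) to give the methyl ketone 1-[6-hydroxy-2,4-bis(methoxymethoxy)-3-prenylphenyl]ethanone F1. Claisen–Schmidt condensation of this ketone with aldehyde 10 (KOH, EtOH/H2O, rt) should give the (E)-2′-hydroxychalcone F2. Its only free phenol closes by oxa-Michael addition (NaOAc, EtOH, reflux) to the racemic tri-MOM flavanone F3. Preparative HPLC on a polysaccharide chiral stationary phase then delivers 15. The unwanted (2S)-tri-MOM flavanone F4 is returned to the NaOAc equilibration, which racemises it through the chalcone, and is recycled.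

Step 7. The silyl triflate may strip MOM groups, the electron-rich acid may decarboxylate, or the deactivated electron-rich aldehyde may acetalise incompletely. The fallback replaces the kinetic silyl-transfer condensation by a thermodynamic acetal exchange; it sets out from 10 and 7 and comes back at 12. Aldehyde 10 is first converted (HC(OMe)3, cat. PPTS, MeOH, rt) into its dimethyl acetal 5-(dimethoxymethyl)-2-(methoxymethoxy)-1,3-diprenylbenzene F5. This acetal is then exchanged with acid 7 (cat. PPTS, toluene, 60 °C, 5 Å MS to take up methanol) to give 12.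

Step 10. The freed phenols may add under protic acid to the neighbouring prenyl double bonds (chroman formation) faster than the last MOM group is solvolysed, and C2 may erode on prolonged heating. The fallback avoids protic acid; it sets out from 15 and comes back at 16. Treatment of 15 with TMSOTf/2,2′-bipyridyl (CH2Cl2, 0 °C) should exchange each aryl MOM ether for a silyl ether, giving the (2R)-tris(trimethylsilyl) ether of the target F6. Stirring this with water at rt hydrolyses the silyl ethers to 16.

**Further compounds**
F1 | step 9 | 1-[6-hydroxy-2,4-bis(methoxymethoxy)-3-(3-methylbut-2-en-1-yl)phenyl]ethanone | CC(=O)c1c(O)cc(OCOC)c(CC=C(C)C)c1OCOC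
F2 | step 9 | (E)-1-[6-hydroxy-2,4-bis(methoxymethoxy)-3-(3-methylbut-2-en-1-yl)phenyl]-3-[4-(methoxymethoxy)-3,5-bis(3-methylbut-2-en-1-yl)phenyl]prop-2-en-1-one | O=C(/C=C/c1cc(CC=C(C)C)c(OCOC)c(CC=C(C)C)c1)c1c(O)cc(OCOC)c(CC=C(C)C)c1OCOC
F3 | step 9 | racemic 2-[4-(methoxymethoxy)-3,5-bis(3-methylbut-2-en-1-yl)phenyl]-5,7-bis(methoxymethoxy)-6-(3-methylbut-2-en-1-yl)-2,3-dihydro-4H-chromen-4-one | CC(C)=CCc1cc(C2CC(=O)c3c(cc(OCOC)c(CC=C(C)C)c3OCOC)O2)cc(CC=C(C)C)c1OCOC
F4 | step 9 | (2S)-2-[4-(methoxymethoxy)-3,5-bis(3-methylbut-2-en-1-yl)phenyl]-5,7-bis(methoxymethoxy)-6-(3-methylbut-2-en-1-yl)-2,3-dihydro-4H-chromen-4-one | CC(C)=CCc1cc([C@@H]2CC(=O)c3c(cc(OCOC)c(CC=C(C)C)c3OCOC)O2)cc(CC=C(C)C)c1OCOC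
F5 | step 7 | 5-(dimethoxymethyl)-2-(methoxymethoxy)-1,3-bis(3-methylbut-2-en-1-yl)benzene | COC(OC)c1cc(CC=C(C)C)c(OCOC)c(CC=C(C)C)c1
F6 | step 10 | (2R)-2-[3,5-bis(3-methylbut-2-en-1-yl)-4-(trimethylsilyloxy)phenyl]-6-(3-methylbut-2-en-1-yl)-5,7-bis(trimethylsilyloxy)-2,3-dihydro-4H-chromen-4-one | CC(C)=CCc1cc([C@H]2CC(=O)c3c(cc(O[Si](C)(C)C)c(CC=C(C)C)c3O[Si](C)(C)C)O2)cc(CC=C(C)C)c1O[Si](C)(C)C
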